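The bond on which the route rests is C2–C3 of the 12-bromododeca-3,11-dien-1-ynyl side chain (C1 is the alkyne carbon on the oxolane ring). The C3–C12 segment hides a symmetric unit: C3 and the bromine-bearing C12 are equivalent termini of (1E,9E)-1,10-dibromodeca-1,9-diene. One desilylative Sonogashira mono-coupling of this bis(vinyl bromide) with a silyl-capped trans-2-ethynyl-5-(3-methoxycarbonylpropyl)oxolane forms the bond, sets the E-enyne and leaves the second C–Br as the terminal bromoalkene. The oxolane ring, its 2,5-trans relationship and the butanoate chain come earlier from one cobalt-catalysed aerobic cyclisation/radical addition cascade of an (S)-propargylic pentenol with methyl acrylate.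

Key step: step 5

Step 1
Reactants: 1 pent-4-enoyl chloride; 2 ethynyltrimethylsilane
Product: 3 1-(trimethylsilyl)hept-6-en-1-yn-3-one
Conditions: PdCl2(PPh3)2 (2 mol%), CuI (4 mol%), Et3N (1.1 equiv), THF, rt
Reagents that add atoms: none
Why: Acyl Sonogashira coupling, in which the acyl–palladium chloride formed by oxidative addition is intercepted by the copper acetylide faster than any reaction at the remote terminal alkene, should give the silyl ynone directly.

Step 2
Reactants: 3 1-(trimethylsilyl)hept-6-en-1-yn-3-one
Product: 4 (3S)-1-(trimethylsilyl)hept-6-en-1-yn-3-ol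
Conditions: Ru[(S,S)-TsNCH(Ph)CH(Ph)NH](p-cymene) (1 mol%), i-PrOH, rt
Reagents that add atoms: none
Why: Noyori asymmetric transfer hydrogenation of an α,β-acetylenic ketone under base-free conditions, in which the alkynyl group takes the place of the aryl group of aryl ketones in the six-membered outer-sphere transition state, should deliver hydride to the face that gives the (S)-carbinol with the (S,S)-ligand while the alkene and the C–Si bond stay untouched.

Step 3
Reactants: 4 (3S)-1-(trimethylsilyl)hept-6-en-1-yn-3-ol; 5 methyl acrylate
Product: 7 methyl 4-[(2R,5S)-5-[(trimethylsilyl)ethynyl]oxolan-2-yl]butanoate, via oxolan-2-ylmethyl radical 6 (not isolated)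
Conditions: Co(btfa)2 [bis(4,4,4-trifluoro-1-phenylbutane-1,3-dionato)cobalt, divalent cobalt] (10 mol%), O2 (1 atm), cyclohexa-1,4-diene (10 equiv), methyl acrylate (10 equiv), toluene, 60 °C
Reagents that add atoms: none
Why: Mukaiyama-type cobalt-catalysed aerobic oxidative alkenol cyclisation terminated by a Giese addition, in which the cobalt-bound alkoxide closes 5-exo onto the terminal alkene through a chair-like transition state with the alkynyl group pseudo-equatorial (which should set the new C–O centre 2,5-trans to the carbinol centre) and the primary radical 6 adds to methyl acrylate before hydrogen-atom transfer from cyclohexa-1,4-diene.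

Step 4
Reactants: 8 deca-1,9-diyne
Product: 10 (1E,9E)-1,10-dibromodeca-1,9-diene, via bis(alkenylzirconocene chloride) 9 (not isolated)
Conditions: Cp2Zr(H)Cl (2.4 equiv), THF, rt, dark; then NBS (2.4 equiv), 0 °C
Reagents that add atoms: N-bromosuccinimide (NBS), O=C1CCC(=O)N1Br
Why: Two-fold hydrozirconation with the Schwartz reagent adds Zr–H syn and anti-Markovnikov to each terminal alkyne and bromodezirconation with NBS proceeds with retention, so both bromoalkenes should be E.

Step 5
Reactants: 7 methyl 4-[(2R,5S)-5-[(trimethylsilyl)ethynyl]oxolan-2-yl]butanoate; 10 (1E,9E)-1,10-dibromodeca-1,9-diene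
Product: 12 methyl 4-[(2R,5S)-5-[(3E,11E)-12-bromododeca-3,11-dien-1-yn-1-yl]oxolan-2-yl]butanoate (the target), via terminal alkyne 11 (not isolated)
Conditions: 10 (4 equiv), Pd(PPh3)4 (5 mol%), CuI (10 mol%), Et3N, degassed THF, rt; TBAF (1.1 equiv, 1 M in THF) added slowly by syringe pump
Reagents that add atoms: none
Why: Fluoride slowly unmasks the terminal alkyne 11 from the C–Si bond, copper acetylide formation follows, zerovalent palladium inserts with retention into one C(sp2)–Br bond of 10, and transmetalation/reductive elimination form the C(sp)–C(sp2) bond (Sonogashira coupling in its desilylative, sila-Sonogashira form). The step closes no ring and creates no stereocentre; the E geometry of the new enyne is carried over unchanged from the (E)-bromoalkene, and the propargylic oxolane centre should not epimerise under fluoride/amine at rt. The selectivity needed is mono- over bis-coupling: the two C–Br termini are identical and insulated by six methylenes, so a four-fold excess of 10 together with the slow, fluoride-gated release of the alkyne should hold double coupling to a statistical minor share, and unreacted 10 is recovered by chromatography. The low standing concentration of free alkyne and rigorous degassing should also suppress Glaser homocoupling. (E)-1-Bromoalkenes have no hydrogen anti to bromine, so base-induced dehydrobromination of 10 or of the product is not expected.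

Compound list
1 | pent-4-enoyl chloride | C=CCCC(=O)Cl | starting material
2 | ethynyltrimethylsilane | C#C[Si](C)(C)C | starting material
3 | 1-(trimethylsilyl)hept-6-en-1-yn-3-one | C=CCCC(=O)C#C[Si](C)(C)C | intermediate
4 | (3S)-1-(trimethylsilyl)hept-6-en-1-yn-3-ol | C=CCC[C@@H](C#C[Si](C)(C)C)O | intermediate
5 | methyl acrylate | C=CC(=O)OC | starting material
6 | {(2R,5S)-5-[(trimethylsilyl)ethynyl]oxolan-2-yl}methyl radical | [CH2][C@@H]1CC[C@@H](C#C[Si](C)(C)C)O1 | intermediate
7 | methyl 4-[(2R,5S)-5-[(trimethylsilyl)ethynyl]oxolan-2-yl]butanoate | COC(=O)CCC[C@@H]1CC[C@@H](C#C[Si](C)(C)C)O1 | intermediate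
8 | deca-1,9-diyne | C#CCCCCCCC#C | starting material
9 | (1E,9E)-deca-1,9-diene-1,10-diylbis[chlorobis(cyclopentadienyl)zirconium] | Cl[Zr](C1C=CC=C1)(C1C=CC=C1)/C=C/CCCCCC/C=C/[Zr](Cl)(C1C=CC=C1)C1C=CC=C1 | intermediate
10 | (1E,9E)-1,10-dibromodeca-1,9-diene | Br/C=C/CCCCCC/C=C/Br | intermediate
11 | methyl 4-[(2R,5S)-5-ethynyloxolan-2-yl]butanoate | COC(=O)CCC[C@@H]1CC[C@@H](C#C)O1 | intermediate
12 | methyl 4-[(2R,5S)-5-[(3E,11E)-12-bromododeca-3,11-dien-1-yn-1-yl]oxolan-2-yl]butanoate | COC(=O)CCC[C@@H]1CC[C@@H](C#C/C=C/CCCCCC/C=C/Br)O1 | target

Total step count: 5. Longest linear sequence: 4 steps (steps 1, 2, 3 and 5); step 4 is a one-step side branch.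

Steps most likely to fail

Step 3. The cyclised radical 6 may take a hydrogen atom from cyclohexa-1,4-diene before it meets the acrylate, the adduct radical may telomerise with more acrylate, the slim alkynyl group may give weaker trans control than an alkyl or aryl group, and the propargylic alcohol may be oxidised to the ynone. Fallback, from 4 back to 7: ring closure and chain extension are separated. Aerobic oxidative cyclisation of 4 with Co(modp)2 [bis(1-morpholinocarbamoyl-4,4-dimethyl-1,3-pentanedionato)cobalt], O2 and t-BuOOH in i-PrOH at 55 °C should give [(2S,5S)-5-[(trimethylsilyl)ethynyl]oxolan-2-yl]methanol F1, from which any cis isomer can be removed by chromatography. Appel iodination (I2, PPh3, imidazole, CH2Cl2) then gives {[(2S,5S)-5-(iodomethyl)oxolan-2-yl]ethynyl}trimethylsilane F2. Giese addition of the derived radical to methyl acrylate 5 (Bu3SnH by syringe pump, AIBN, benzene, 80 °C) returns to 7.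

Step 5. Coupling may occur at both C–Br termini, the released alkyne may dimerise oxidatively, or oxidative addition into the bromoalkene may be sluggish at the temperature the ester and fluoride allow. Fallback, from 7 and 8 back to 12: the two termini of the C10 unit are differentiated before the coupling. Diyne 8, used in excess, is mono-hydrozirconated and brominated (Cp2Zr(H)Cl 0.5 equiv, then NBS) to (E)-1-bromodec-1-en-9-yne F3. A second hydrozirconation with iodine quench gives (1E,9E)-1-bromo-10-iododeca-1,9-diene F4. Silane 7 is cleaved with K2CO3 in MeOH to the terminal alkyne 11, now isolated. Classical Sonogashira coupling of 11 with F4 (Pd(PPh3)4, CuI, Et3N, THF, 0 °C to rt) should engage only the C–I terminus and give 12 with no statistical element at the late stage.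

Step 1. The enolisable acid chloride may form a ketene with Et3N, and 2 may dimerise oxidatively. Fallback, from 1 back to 3: 1 is converted with MeNHOMe·HCl and Et3N in CH2Cl2 into N-methoxy-N-methylpent-4-enamide F5. Addition of lithium (trimethylsilyl)acetylide (from 2 and n-BuLi, THF, −78 °C) to this Weinreb amide gives 3 after aqueous work-up.

Further compounds
F1 | step 3 | [(2S,5S)-5-[(trimethylsilyl)ethynyl]oxolan-2-yl]methanol | OC[C@@H]1CC[C@@H](C#C[Si](C)(C)C)O1
F2 | step 3 | {[(2S,5S)-5-(iodomethyl)oxolan-2-yl]ethynyl}trimethylsilane | IC[C@@H]1CC[C@@H](C#C[Si](C)(C)C)O1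
F3 | step 5 | (E)-1-bromodec-1-en-9-yne | Br/C=C/CCCCCCC#C
F4 | step 5 | (1E,9E)-1-bromo-10-iododeca-1,9-diene | Br/C=C/CCCCCC/C=C/I
F5 | step 1 | N-methoxy-N-methylpent-4-enamide | C=CCCC(=O)N(C)OC
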